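At early times Sunday's flask held more D than it kept, 50.0% at 3.00 min against 36.6% at 50.0 min, while Z climbed from 17.9% to 44.3%. So D can go back, and I looked for what stays put once Z has stopped.

| setting | Sunday's | Wednesday's | Monday's | flask |
|---|---|---|---|---|
| Q | 0.60 M | 1.4 M | 0.90 M | 0.90 M |
| L | 0.72 M | 0.72 M | 0.36 M | 0.720 M |
| G | 0.27 M | 0.27 M | 0.27 M | 0.270 M |
| E | 39 mM | 39 mM | 39 mM | 39 mM |
| remark | run made earlier | run made earlier | run made earlier |  |
| time |  |  |  | 1.0 h |

| run | time / min | D / % | Z / % |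
|---|---|---|---|
| Sunday's | 3.00 | 50.0 | 17.9 |
| Sunday's | 10.0 | 43.1 | 32.6 |
| Sunday's | 15.0 | 40.5 | 39.2 |
| Sunday's | 25.0 | 39.0 | 43.1 |
| Sunday's | 40.0 | 36.4 | 43.8 |
| Sunday's | 50.0 | 36.6 | 44.3 |
| Wednesday's | 8.00 | 36.8 | 19.2 |
| Wednesday's | 15.0 | 36.1 | 18.6 |
| Wednesday's | 25.0 | 35.3 | 19.6 |
| Wednesday's | 30.0 | 36.1 | 20.1 |
| Wednesday's | 40.0 | 36.7 | 19.0 |
| Wednesday's | 50.0 | 36.2 | 18.8 |
| Monday's | 4.00 | 25.3 | 23.7 |
| Monday's | 12.0 | 25.5 | 29.4 |
| Monday's | 20.0 | 23.7 | 30.1 |
| Monday's | 30.0 | 25.1 | 29.4 |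
| Monday's | 50.0 | 24.4 | 30.3 |

(each reading ± 0.5 percentage points)

- the numbers in the tables scatter with a standard deviation of 0.5 percentage points

I read the last row of each table. In concentrations, cZ ended at 0.266 M on Sunday, 0.263 M on Wednesday and 0.273 M on Monday, each near the 0.27 M of G charged, so I took G as the limiting reagent of Z. Let cR be the Q charged minus cD minus cZ, and cL the L charged minus cD. Monday's row gives 3.84 M⁻¹ for the holding quotient, cD over cR times cL, an equilibrium constant if it stays put. Sunday's row gives 3.83 M⁻¹ and Wednesday's 3.77 M⁻¹, though the Q charged ran from 0.60 M to 1.4 M.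

- ratio of D to Z at 3.0 s
- ratio of D to Z at 1.0 h

For the flask I set cZ to the G charged and solved the quotient for cD, which gave 0.364 M and a ratio of 1.35 at 1.0 h. For 3.0 s I committed to nothing, since the earliest reading stands at 3.00 min.

The forecast gave 88 and 1.35, and said of the first: “Slower equilibration would lower this considerably”.

The flask gave 59.0 and 1.35. The forecast's early ratio stood 1.49 times too high, and the late ratio agreed with mine.

    Q + E → E + J (k = 4.90 M⁻¹ s⁻¹)
    L + E + J ⇌ E + D (K = 3.90 M⁻¹, k = 8.80 M⁻² s⁻¹)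
    J + G → Z (k = 0.0130 M⁻¹ s⁻¹)

In the flask the rest cR was J, 29.4% of the Q charged at 1.00 h, with Q at 0%. On the neighbour flask with 0.43 M of L, the same quotient and G charge gave me cD of 0.254 M and a ratio of 0.941, just under one, the even split of D and Z. That neighbour ended at 0.946, with D at 28.4% and Z at 30.0% of the Q charged.

The data were generated by integration on assumed constants; scatter was added.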